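**Plan**

- Retrosynthetic cuts, in order: the two phenol O–benzyl bonds; the bond from the exocyclic CH2 on C3 to its aryl ring (back to a C3‑methyl group and an aryl iodide); C3–CH3; C4–CH2Ar; this leaves an (S)‑malic ester.
- Enabling feature: in the γ‑lactone (O1, C2 carbonyl, C3, C4, C5), C3 is a quaternary carbinol carbon and its exocyclic carbon lies β to C2. With the lactone opened to an N‑(quinolin‑8‑yl) amide at C2, palladium reaches that carbon through a five‑membered palladacycle, so the benzylic CH2 is carried as a methyl group and arylated late.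
- Forward order: malate chain, C4 benzylation, dioxolanone, C3 methylation, reduction and lactone closure, lactone opened to the directing amide with O3/O5 tied in a temporary 1,3‑dioxane, C–H arylation, acid re‑closes the lactone and expels the auxiliary, hydrogenolysis.
- Stereochemistry: C3 comes from (S)‑malic acid by self‑regeneration of the stereocentre (cis tert‑butyl dioxolanone, methyl enters anti to tert‑butyl, net retention). C4 comes from the anti‑selective alkylation of the malate dianion. The key step touches neither centre.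

Key step: step 10

Remark: lactone atoms are numbered O1, C2 (carbonyl), C3 (carbinol), C4, C5; the target is read as the (3S,4S) isomer with the two benzyl groups trans, and compounds 1, 3 and 14 are taken as catalogue materials.

**Route**

Step 1
Reactants: 1 [4-(benzyloxy)-3-methoxyphenyl]methanol
Product: 2 1-(benzyloxy)-4-(bromomethyl)-2-methoxybenzene
Conditions: PBr3 (0.4 equiv), Et2O, 0 °C
Reagents that add atoms: phosphorus tribromide, BrP(Br)Br
Why: Bromination of an electron-rich benzylic alcohol through its phosphite ester (nucleophilic displacement by bromide); the aryl benzyl ether is inert at 0 °C.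

Step 2
Reactants: 3 diisopropyl (S)-malate; 2 1-(benzyloxy)-4-(bromomethyl)-2-methoxybenzene
Product: 5 diisopropyl (2S,3R)-3-[4-(benzyloxy)-3-methoxybenzyl]-2-hydroxybutanedioate, via malate dilithium alkoxide-enolate 4 (not isolated)
Conditions: LiN(SiMe3)2 (2.1 equiv), THF, −78 → −20 °C; then 2, −78 → 0 °C; AcOH quench
Reagents that add atoms: none
Why: Fráter–Seebach alkylation: the lithium-chelated alkoxide-enolate should be benzylated on the face away from the C1 ester group, giving the anti (2S,3R) product and so setting the future C4 of the lactone.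

Step 3
Reactants: 5 diisopropyl (2S,3R)-3-[4-(benzyloxy)-3-methoxybenzyl]-2-hydroxybutanedioate
Product: 6 (2S,3R)-3-[4-(benzyloxy)-3-methoxybenzyl]-2-hydroxybutanedioic acid
Conditions: KOH, H2O/1,4-dioxane, rt; then aq. HCl to pH 1
Reagents that add atoms: potassium hydroxide, [K+].[OH-]
Why: Ester saponification; each ester becomes a non-enolizable carboxylate as it is cleaved, so C3 should not epimerize, and the benzyl ether is stable to base.

Step 4
Reactants: 6 (2S,3R)-3-[4-(benzyloxy)-3-methoxybenzyl]-2-hydroxybutanedioic acid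
Product: 7 (2R)-3-[4-(benzyloxy)-3-methoxyphenyl]-2-[(2S,4S)-2-tert-butyl-5-oxo-1,3-dioxolan-4-yl]propanoic acid
Conditions: pivalaldehyde, TsOH·H2O (cat.), H2SO4 (cat.), pentane/CH2Cl2, reflux, water separator
Reagents that add atoms: pivalaldehyde, CC(C)(C)C=O
Why: Acid-catalysed acetalization of the α-hydroxy acid unit (dioxolanone formation); the five-membered 1,3-dioxolan-4-one is preferred over the six-membered ring through the other acid, and the cis isomer (new acetal centre S) is the thermodynamic product, to be purified by crystallization.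

Step 5
Reactants: 7 (2R)-3-[4-(benzyloxy)-3-methoxyphenyl]-2-[(2S,4S)-2-tert-butyl-5-oxo-1,3-dioxolan-4-yl]propanoic acid
Product: 9 (2R)-3-[4-(benzyloxy)-3-methoxyphenyl]-2-[(2S,4S)-2-tert-butyl-4-methyl-5-oxo-1,3-dioxolan-4-yl]propanoic acid, via dilithium carboxylate-enolate 8 (not isolated)
Conditions: LiN(SiMe3)2 (2.2 equiv), THF, −78 °C; MeI, −78 → −30 °C; aq. HCl
Reagents that add atoms: iodomethane, CI
Why: Enolate alkylation under self-regeneration of the stereocentre: the first equivalent of base gives the carboxylate, the second the dioxolanone enolate, and MeI should enter anti to the tert-butyl group, so methyl replaces the former hydrogen with retention and creates the quaternary carbinol carbon (future C3, S).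

Step 6
Reactants: 9 (2R)-3-[4-(benzyloxy)-3-methoxyphenyl]-2-[(2S,4S)-2-tert-butyl-4-methyl-5-oxo-1,3-dioxolan-4-yl]propanoic acid
Product: 11 (3S,4S)-4-[4-(benzyloxy)-3-methoxybenzyl]-3-hydroxy-3-methyloxolan-2-one, via hydroxy dioxolanone 10 (not isolated)
Conditions: BH3·SMe2, THF, 0 °C → rt; MeOH; then TFA (cat.), CH2Cl2, rt
Reagents that add atoms: none
Why: Chemoselective borane reduction of the free carboxylic acid (acyloxyborane pathway) followed by acid-catalysed transesterification, in which the new primary hydroxyl attacks the acetal-ester carbonyl (5-exo-trig), closes the γ-lactone and releases pivalaldehyde without touching either stereocentre.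

Step 7
Reactants: 11 (3S,4S)-4-[4-(benzyloxy)-3-methoxybenzyl]-3-hydroxy-3-methyloxolan-2-one
Product: 12 (2S,3S)-3-[4-(benzyloxy)-3-methoxybenzyl]-2,4-dihydroxy-2-methyl-N-(quinolin-8-yl)butanamide
Conditions: 8-aminoquinoline (3 equiv), AlMe3 (4 equiv), toluene, 0 → 80 °C; aq. potassium sodium tartrate work-up
Reagents that add atoms: 8-aminoquinoline, Nc1cccc2cccnc12
Why: Weinreb-type aminolysis: the dimethylaluminium amide of 8-aminoquinoline opens the lactone at C2 to the γ-hydroxy amide and installs the bidentate directing group, the tertiary hydroxyl being carried as its aluminium alkoxide.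

Step 8
Reactants: 12 (2S,3S)-3-[4-(benzyloxy)-3-methoxybenzyl]-2,4-dihydroxy-2-methyl-N-(quinolin-8-yl)butanamide
Product: 13 (4S,5S)-5-[4-(benzyloxy)-3-methoxybenzyl]-2,2,4-trimethyl-N-(quinolin-8-yl)-1,3-dioxane-4-carboxamide
Conditions: 2,2-dimethoxypropane, PPTS (cat.), CH2Cl2, rt
Reagents that add atoms: 2,2-dimethoxypropane, COC(C)(C)OC
Why: Transketalization of the 1,3-diol (tertiary and primary hydroxyl) to the isopropylidene acetal; the temporary 1,3-dioxane ring blocks relactonization and masks both hydroxyls for the metal-mediated step.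

Step 9
Reactants: 14 4-iodo-2-methoxyphenol
Product: 15 1-(benzyloxy)-4-iodo-2-methoxybenzene
Conditions: BnBr, K2CO3, DMF, rt
Reagents that add atoms: benzyl bromide, BrCc1ccccc1
Why: Williamson ether synthesis on the phenoxide.

Step 10
Reactants: 13 (4S,5S)-5-[4-(benzyloxy)-3-methoxybenzyl]-2,2,4-trimethyl-N-(quinolin-8-yl)-1,3-dioxane-4-carboxamide; 15 1-(benzyloxy)-4-iodo-2-methoxybenzene
Product: 16 (4S,5S)-4,5-bis[4-(benzyloxy)-3-methoxybenzyl]-2,2-dimethyl-N-(quinolin-8-yl)-1,3-dioxane-4-carboxamide
Conditions: Pd(OAc)2 (10 mol %), AgOAc (1.5 equiv), 15 (3 equiv), toluene, 110 °C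
Reagents that add atoms: none
Why: The deprotonated amide nitrogen and the quinoline nitrogen of 13 bind divalent palladium as an N,N-chelate next to the methyl group on the dioxane C4; acetate-assisted concerted metalation–deprotonation of a methyl C–H bond gives a five-membered palladacycle, oxidative addition of 15 raises it to tetravalent palladium, and C–C reductive elimination forms the CH2–aryl bond while AgOAc takes up iodide and returns Pd(OAc)2. The closest known reaction type is the 8-aminoquinoline-directed β-C(sp3)–H arylation of α-quaternary carboxamides such as pivalamides and O-protected 2-hydroxy-2-methylpropanamides with aryl iodides. No ring of the product is closed; only the transient palladacycle forms, by five-membered cyclometalation. No stereocentre is created, and the quaternary C4 and the C5 methine of the dioxane cannot enolize and should keep their configuration. The step needs site selectivity and mono-arylation: the methyl group is the only primary C–H β to the amide, the other β C–H (C5) is a hindered methine, the benzylic and OCH2 hydrogens are γ and would need six-membered palladacycles, and a second arylation at the new crowded benzylic CH2 should be slow and is limited by stopping at full consumption of 13. β-Oxygen elimination is disfavoured because the C4–O bond is held in the dioxane ring and cannot become syn-coplanar with the C–Pd bond.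

Step 11
Reactants: 16 (4S,5S)-4,5-bis[4-(benzyloxy)-3-methoxybenzyl]-2,2-dimethyl-N-(quinolin-8-yl)-1,3-dioxane-4-carboxamide
Product: 18 (3S,4S)-3,4-bis[4-(benzyloxy)-3-methoxybenzyl]-3-hydroxyoxolan-2-one, via diol amide 17 (not isolated)
Conditions: TsOH·H2O (3 equiv), 1,4-dioxane/H2O (10:1), 90 °C
Reagents that add atoms: none
Why: Acid hydrolysis of the acetonide frees the primary hydroxyl, which attacks the protonated N-quinolinyl amide intramolecularly (5-exo-trig acyl substitution), so lactone closure and loss of the auxiliary as its ammonium salt are one event; aryl benzyl ethers and the tertiary α-hydroxy lactone should survive.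

Step 12
Reactants: 18 (3S,4S)-3,4-bis[4-(benzyloxy)-3-methoxybenzyl]-3-hydroxyoxolan-2-one
Product: 19 (3S,4S)-3-hydroxy-3,4-bis(4-hydroxy-3-methoxybenzyl)oxolan-2-one (target)
Conditions: H2 (1 atm), 10% Pd/C, EtOAc/EtOH, rt
Reagents that add atoms: none
Why: Catalytic hydrogenolysis of the two aryl benzyl ethers; the lactone, the non-benzylic tertiary alcohol and the ArCH2–C bonds are not cleaved.

**Compound list**

1 | [4-(benzyloxy)-3-methoxyphenyl]methanol | COc1cc(CO)ccc1OCc1ccccc1 | starting material
2 | 1-(benzyloxy)-4-(bromomethyl)-2-methoxybenzene | COc1cc(CBr)ccc1OCc1ccccc1 | intermediate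
3 | diisopropyl (S)-malate | CC(C)OC(=O)C[C@H](O)C(=O)OC(C)C | starting material
4 | malate dilithium alkoxide-enolate (C2 alkoxide, C3 enolate of 3) | CC(C)OC(=O)[C@@H]([O-])C=C([O-])OC(C)C.[Li+].[Li+] | intermediate
5 | diisopropyl (2S,3R)-3-[4-(benzyloxy)-3-methoxybenzyl]-2-hydroxybutanedioate | CC(C)OC(=O)[C@@H](O)[C@@H](Cc1ccc(OCc2ccccc2)c(OC)c1)C(=O)OC(C)C | intermediate
6 | (2S,3R)-3-[4-(benzyloxy)-3-methoxybenzyl]-2-hydroxybutanedioic acid | OC(=O)[C@@H](O)[C@@H](Cc1ccc(OCc2ccccc2)c(OC)c1)C(=O)O | intermediate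
7 | (2R)-3-[4-(benzyloxy)-3-methoxyphenyl]-2-[(2S,4S)-2-tert-butyl-5-oxo-1,3-dioxolan-4-yl]propanoic acid | O=C1O[C@@H](C(C)(C)C)O[C@H]1[C@@H](Cc1ccc(OCc2ccccc2)c(OC)c1)C(=O)O | intermediate
8 | dilithium carboxylate-enolate of 7 | [O-]C1=C([C@@H](Cc2ccc(OCc3ccccc3)c(OC)c2)C(=O)[O-])O[C@H](C(C)(C)C)O1.[Li+].[Li+] | intermediate
9 | (2R)-3-[4-(benzyloxy)-3-methoxyphenyl]-2-[(2S,4S)-2-tert-butyl-4-methyl-5-oxo-1,3-dioxolan-4-yl]propanoic acid | O=C1O[C@@H](C(C)(C)C)O[C@@]1(C)[C@@H](Cc1ccc(OCc2ccccc2)c(OC)c1)C(=O)O | intermediate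
10 | hydroxy dioxolanone: (2S,5S)-5-[(2S)-1-[4-(benzyloxy)-3-methoxyphenyl]-3-hydroxypropan-2-yl]-2-tert-butyl-5-methyl-1,3-dioxolan-4-one | O=C1O[C@@H](C(C)(C)C)O[C@@]1(C)[C@@H](Cc1ccc(OCc2ccccc2)c(OC)c1)CO | intermediate
11 | (3S,4S)-4-[4-(benzyloxy)-3-methoxybenzyl]-3-hydroxy-3-methyloxolan-2-one | O=C1OC[C@H](Cc2ccc(OCc3ccccc3)c(OC)c2)[C@]1(C)O | intermediate
12 | (2S,3S)-3-[4-(benzyloxy)-3-methoxybenzyl]-2,4-dihydroxy-2-methyl-N-(quinolin-8-yl)butanamide | O=C(Nc1cccc2cccnc12)[C@@](C)(O)[C@@H](Cc1ccc(OCc2ccccc2)c(OC)c1)CO | intermediate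
13 | (4S,5S)-5-[4-(benzyloxy)-3-methoxybenzyl]-2,2,4-trimethyl-N-(quinolin-8-yl)-1,3-dioxane-4-carboxamide | O=C(Nc1cccc2cccnc12)[C@@]1(C)OC(C)(C)OC[C@@H]1Cc1ccc(OCc2ccccc2)c(OC)c1 | intermediate
14 | 4-iodo-2-methoxyphenol | COc1cc(I)ccc1O | starting material
15 | 1-(benzyloxy)-4-iodo-2-methoxybenzene | COc1cc(I)ccc1OCc1ccccc1 | intermediate
16 | (4S,5S)-4,5-bis[4-(benzyloxy)-3-methoxybenzyl]-2,2-dimethyl-N-(quinolin-8-yl)-1,3-dioxane-4-carboxamide | O=C(Nc1cccc2cccnc12)[C@@]1(Cc2ccc(OCc3ccccc3)c(OC)c2)OC(C)(C)OC[C@@H]1Cc1ccc(OCc2ccccc2)c(OC)c1 | intermediate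
17 | diol amide: (2S,3S)-2,3-bis[4-(benzyloxy)-3-methoxybenzyl]-2,4-dihydroxy-N-(quinolin-8-yl)butanamide | O=C(Nc1cccc2cccnc12)[C@@](Cc1ccc(OCc2ccccc2)c(OC)c1)(O)[C@@H](Cc1ccc(OCc2ccccc2)c(OC)c1)CO | intermediate
18 | (3S,4S)-3,4-bis[4-(benzyloxy)-3-methoxybenzyl]-3-hydroxyoxolan-2-one | O=C1OC[C@H](Cc2ccc(OCc3ccccc3)c(OC)c2)[C@]1(Cc1ccc(OCc2ccccc2)c(OC)c1)O | intermediate
19 | (3S,4S)-3-hydroxy-3,4-bis(4-hydroxy-3-methoxybenzyl)oxolan-2-one | COc1cc(C[C@H]2COC(=O)[C@]2(O)Cc2ccc(O)c(OC)c2)ccc1O | target

**Count**

Total steps: 12. Longest linear sequence: 11 steps (from 1 through steps 1–8 and 10–12); malate 3 enters this line at step 2, and step 9 is a one-step side branch.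

**Steps most likely to fail**

1. Step 10 (C–H arylation). Possible failures are slow cyclometalation at the crowded methyl group, over-arylation of the new benzylic position, or acid-triggered loss of the acetonide at 110 °C followed by loss of the auxiliary. Fallback, setting out from 7 and returning at 18: the C3–CH2 bond is made instead of the CH2–aryl bond. Acid 7 is converted to its dilithium carboxylate-enolate 8 as in step 5 and alkylated with bromide 2 in place of MeI, anti to the tert-butyl group, to give the doubly benzylated dioxolanone acid F1. BH3·SMe2 reduction gives the doubly benzylated hydroxy dioxolanone F2, and catalytic TFA closes the lactone with loss of pivalaldehyde to give 18.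

2. Step 7 (lactone aminolysis). Possible failures are sluggish acyl transfer from a lactone carbonyl flanked by a quaternary carbon to a weakly nucleophilic aromatic amine, and reclosure of the hydroxy amide to the lactone during work-up. Fallback, setting out from 9 and returning at 12: the amide is made from the more reactive dioxolanone and the lactone is never formed. Acid 9 is reduced with BH3·SMe2 and worked up without acid to give hydroxy dioxolanone 10, which is silylated (t-BuMe2SiCl, imidazole) to the silyl ether dioxolanone F3. The lithium amide of 8-aminoquinoline (from LiN(SiMe3)2) opens the dioxolanone carbonyl with loss of pivalaldehyde to give the silylated hydroxy amide F4, and Bu4NF gives 12.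

3. Step 8 (acetonide formation). Possible failures are acid-triggered relactonization with loss of the auxiliary competing with ketal formation at the hindered tertiary hydroxyl, and strain in the fully substituted 1,3-dioxane. Fallback, setting out from 12 and returning at 18: both hydroxyls are protected under basic conditions as acyclic silyl ethers. Et3SiOTf and 2,6-lutidine give the bis(triethylsilyl) ether amide F5, and the conditions of step 10 with 15 give the arylated bis(triethylsilyl) ether amide F6. The conditions of step 11 then remove both silyl groups and close the lactone through 17 to give 18.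

**Further compounds**

F1 | step 10 | (2R)-3-[4-(benzyloxy)-3-methoxyphenyl]-2-[(2S,4S)-4-[4-(benzyloxy)-3-methoxybenzyl]-2-tert-butyl-5-oxo-1,3-dioxolan-4-yl]propanoic acid | O=C1O[C@@H](C(C)(C)C)O[C@@]1(Cc1ccc(OCc2ccccc2)c(OC)c1)[C@@H](Cc1ccc(OCc2ccccc2)c(OC)c1)C(=O)O
F2 | step 10 | (2S,5S)-5-[4-(benzyloxy)-3-methoxybenzyl]-5-[(2S)-1-[4-(benzyloxy)-3-methoxyphenyl]-3-hydroxypropan-2-yl]-2-tert-butyl-1,3-dioxolan-4-one | O=C1O[C@@H](C(C)(C)C)O[C@@]1(Cc1ccc(OCc2ccccc2)c(OC)c1)[C@@H](Cc1ccc(OCc2ccccc2)c(OC)c1)CO
F3 | step 7 | (2S,5S)-5-[(2S)-1-[4-(benzyloxy)-3-methoxyphenyl]-3-[(tert-butyldimethylsilyl)oxy]propan-2-yl]-2-tert-butyl-5-methyl-1,3-dioxolan-4-one | O=C1O[C@@H](C(C)(C)C)O[C@@]1(C)[C@@H](Cc1ccc(OCc2ccccc2)c(OC)c1)CO[Si](C)(C)C(C)(C)C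
F4 | step 7 | (2S,3S)-3-[4-(benzyloxy)-3-methoxybenzyl]-4-[(tert-butyldimethylsilyl)oxy]-2-hydroxy-2-methyl-N-(quinolin-8-yl)butanamide | O=C(Nc1cccc2cccnc12)[C@@](C)(O)[C@@H](Cc1ccc(OCc2ccccc2)c(OC)c1)CO[Si](C)(C)C(C)(C)C
F5 | step 8 | (2S,3S)-3-[4-(benzyloxy)-3-methoxybenzyl]-2-methyl-N-(quinolin-8-yl)-2,4-bis[(triethylsilyl)oxy]butanamide | O=C(Nc1cccc2cccnc12)[C@@](C)(O[Si](CC)(CC)CC)[C@@H](Cc1ccc(OCc2ccccc2)c(OC)c1)CO[Si](CC)(CC)CC
F6 | step 8 | (2S,3S)-2,3-bis[4-(benzyloxy)-3-methoxybenzyl]-N-(quinolin-8-yl)-2,4-bis[(triethylsilyl)oxy]butanamide | O=C(Nc1cccc2cccnc12)[C@@](Cc1ccc(OCc2ccccc2)c(OC)c1)(O[Si](CC)(CC)CC)[C@@H](Cc1ccc(OCc2ccccc2)c(OC)c1)CO[Si](CC)(CC)CC
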